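The dimer is cut at the interflavan C4–C8 bond into an epiafzelechin C4 electrophile and an epicatechin C8 nucleophile, and both flavan-3-ols are made by one sequence. Everything rests on the C3–C4 bond of ring C of the epicatechin unit: C4 is a benzylic CH2 on ring A and C3 carries oxygen, so this bond is the reduced form of a styrenyl enol ether. Ring-closing metathesis of an acyclic diene, the 2-vinylaryl ether of a 2-methoxyallyl unit whose C2 is set by catalytic O–H insertion, closes ring C at C3=C4; hydrolysis gives the flavan-3-one, and C2 then relays its configuration to C3 by hydride reduction.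

Key step: step 7

Remark on the chemistry: in steps 5 and 10 the antipode of the spiro bis(oxazoline) ligand is taken that delivers the (R)-esters; the sense of induction is assumed, and the other antipode would be used if it proved opposite.

Step 1
Reactants: 1 2,4,6-trihydroxybenzaldehyde
Product: 2 2,4-bis(benzyloxy)-6-hydroxybenzaldehyde
Conditions: BnBr (2.1 equiv), K2CO3 (2.2 equiv), DMF, 0 °C to rt
Reagents that add atoms: benzyl bromide, BrCc1ccccc1
Why: Williamson etherification; the hydroxyl that stays hydrogen-bonded to the formyl group is the least nucleophilic, so alkylation should stop at the dibenzyl ether.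

Step 2
Reactants: 2 2,4-bis(benzyloxy)-6-hydroxybenzaldehyde
Product: 3 3,5-bis(benzyloxy)-2-vinylphenol
Conditions: Ph3PCH3Br (2.5 equiv), KOtBu (2.4 equiv), THF, 0 °C to rt; pH 7 buffer work-up, used at once
Reagents that add atoms: methyltriphenylphosphonium bromide, C[P+](c1ccccc1)(c1ccccc1)c1ccccc1.[Br-]
Why: Wittig methylenation, in which the first equivalent of ylide forms the phenoxide and the second olefinates the aldehyde.

Step 3
Reactants: 4 methyl 2-(3,4-dihydroxyphenyl)acetate
Product: 5 methyl 2-[3,4-bis(benzyloxy)phenyl]acetate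
Conditions: BnBr (2.2 equiv), K2CO3, acetone, reflux
Reagents that add atoms: benzyl bromide, BrCc1ccccc1
Why: Williamson etherification of both catechol hydroxyls, with the methyl ester inert to carbonate in acetone.

Step 4
Reactants: 5 methyl 2-[3,4-bis(benzyloxy)phenyl]acetate
Product: 6 methyl 2-[3,4-bis(benzyloxy)phenyl]-2-diazoacetate
Conditions: p-ABSA (1.2 equiv), DBU, MeCN, 0 °C to rt
Reagents that add atoms: 4-acetamidobenzenesulfonyl azide (p-ABSA), CC(=O)Nc1ccc(cc1)S(=O)(=O)N=[N+]=[N-]
Why: Regitz diazo transfer onto the benzylic ester enolate, which DBU forms readily.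

Step 5
Reactants: 6 methyl 2-[3,4-bis(benzyloxy)phenyl]-2-diazoacetate; 3 3,5-bis(benzyloxy)-2-vinylphenol
Product: 7 methyl (2R)-2-[3,5-bis(benzyloxy)-2-vinylphenoxy]-2-[3,4-bis(benzyloxy)phenyl]acetate
Conditions: PdCl2(PhCN)2 (5 mol%), 7,7'-bis(4-phenyl-4,5-dihydrooxazol-2-yl)-1,1'-spirobiindane (one antipode, 6 mol%), NaB[3,5-(CF3)2C6H3]4 (12 mol%), 5 Å MS, CHCl3, 25 °C, slow addition of 6
Reagents that add atoms: none
Why: Enantioselective metal-carbene O–H insertion, in which the phenol oxygen attacks the palladium carbene from 6 and the chiral ligand steers the proton shift of the ylide, setting the future C2 as R; O–H insertion is expected to outrun cyclopropanation of the styrene.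

Step 6
Reactants: 7 methyl (2R)-2-[3,5-bis(benzyloxy)-2-vinylphenoxy]-2-[3,4-bis(benzyloxy)phenyl]acetate
Product: 8 1,5-bis(benzyloxy)-3-{[(1R)-1-[3,4-bis(benzyloxy)phenyl]-2-methoxyprop-2-en-1-yl]oxy}-2-vinylbenzene
Conditions: Cp2TiMe2 (3 equiv), toluene/THF, 65 °C, dark; basic alumina
Reagents that add atoms: dimethyltitanocene, C[Ti](C)(C1C=CC=C1)C1C=CC=C1
Why: Petasis methylenation of the ester carbonyl through Cp2Ti=CH2 gives the enol ether under non-basic conditions, so the acidic C2–H is not touched.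

Step 7
Reactants: 8 1,5-bis(benzyloxy)-3-{[(1R)-1-[3,4-bis(benzyloxy)phenyl]-2-methoxyprop-2-en-1-yl]oxy}-2-vinylbenzene
Product: 10 (2R)-5,7-bis(benzyloxy)-2-[3,4-bis(benzyloxy)phenyl]chroman-3-one, via cyclic enol ether 9 (not isolated)
Conditions: second-generation Grubbs catalyst RuCl2(=CHPh)(PCy3)(H2IMes) (10 mol%), 1,4-benzoquinone (20 mol%), toluene (0.005 M), 70 °C; then oxalic acid, THF/H2O, 0 °C
Reagents that add atoms: water, O
Why: Ring-closing olefin metathesis: the ruthenium alkylidene loads onto the monosubstituted styrene carbon (C4), forms a ruthenacyclobutane with the 1,1-disubstituted enol ether and expels ethylene, joining C4 to C3 as the C3=C4 bond of enol ether 9; mild acid then protonates C4 and adds water at C3 to give ketone 10. The closest known reaction type is enol ether–olefin ring-closing metathesis as used for cyclic enol ethers, together with the diene ring-closing metathesis of 2-vinylphenyl allyl ethers to 2H-chromenes. Ring C is the only ring closed, a six-membered ring formed by metathesis between the two alkene termini held by the C4a–C8a–O1–C2 tether. No new stereocenter is formed, and C2 is untouched because neither the metathesis nor the short cold hydrolysis is basic. The step needs initiation at the styrene and not at the enol ether, which the lower substitution of the vinyl group secures, and ring closure over dimerization, which high dilution and the six-membered ring secure. It also needs the double bond to stay at C3=C4 and not move to C2=C3, for which 1,4-benzoquinone is added to intercept ruthenium hydrides.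

Step 8
Reactants: 10 (2R)-5,7-bis(benzyloxy)-2-[3,4-bis(benzyloxy)phenyl]chroman-3-one
Product: 11 (2R,3R)-5,7-bis(benzyloxy)-2-[3,4-bis(benzyloxy)phenyl]chroman-3-ol (5,7,3',4'-tetra-O-benzyl-(−)-epicatechin)
Conditions: LiBH(s-Bu)3 (L-selectride), LiBr, THF, −78 °C; then H2O
Reagents that add atoms: none
Why: Substrate-controlled ketone reduction, in which the bulky hydride attacks C3 from the face opposite the C2 aryl group, so the hydroxyl should end cis to the aryl (3R).

Step 9
Reactants: 12 methyl 2-[4-(benzyloxy)phenyl]acetate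
Product: 13 methyl 2-[4-(benzyloxy)phenyl]-2-diazoacetate
Conditions: p-ABSA (1.2 equiv), DBU, MeCN, 0 °C to rt
Reagents that add atoms: 4-acetamidobenzenesulfonyl azide (p-ABSA), CC(=O)Nc1ccc(cc1)S(=O)(=O)N=[N+]=[N-]
Why: Regitz diazo transfer onto the benzylic ester enolate.

Step 10
Reactants: 13 methyl 2-[4-(benzyloxy)phenyl]-2-diazoacetate; 3 3,5-bis(benzyloxy)-2-vinylphenol
Product: 14 methyl (2R)-2-[3,5-bis(benzyloxy)-2-vinylphenoxy]-2-[4-(benzyloxy)phenyl]acetate
Conditions: PdCl2(PhCN)2 (5 mol%), the same spiro bis(oxazoline) antipode (6 mol%), NaB[3,5-(CF3)2C6H3]4 (12 mol%), 5 Å MS, CHCl3, 25 °C, slow addition of 13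
Reagents that add atoms: none
Why: Enantioselective metal-carbene O–H insertion as in step 5, with the ligand-controlled proton shift setting the future C2 of the epiafzelechin unit as R.

Step 11
Reactants: 14 methyl (2R)-2-[3,5-bis(benzyloxy)-2-vinylphenoxy]-2-[4-(benzyloxy)phenyl]acetate
Product: 15 1,5-bis(benzyloxy)-3-{[(1R)-1-[4-(benzyloxy)phenyl]-2-methoxyprop-2-en-1-yl]oxy}-2-vinylbenzene
Conditions: Cp2TiMe2 (3 equiv), toluene/THF, 65 °C, dark; basic alumina
Reagents that add atoms: dimethyltitanocene, C[Ti](C)(C1C=CC=C1)C1C=CC=C1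
Why: Petasis methylenation of the ester carbonyl under non-basic conditions, leaving C2 intact.

Step 12
Reactants: 15 1,5-bis(benzyloxy)-3-{[(1R)-1-[4-(benzyloxy)phenyl]-2-methoxyprop-2-en-1-yl]oxy}-2-vinylbenzene
Product: 17 (2R)-5,7-bis(benzyloxy)-2-[4-(benzyloxy)phenyl]chroman-3-one, via cyclic enol ether 16 (not isolated)
Conditions: second-generation Grubbs catalyst RuCl2(=CHPh)(PCy3)(H2IMes) (10 mol%), 1,4-benzoquinone (20 mol%), toluene (0.005 M), 70 °C; then oxalic acid, THF/H2O, 0 °C
Reagents that add atoms: water, O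
Why: Enol ether–olefin ring-closing metathesis closes ring C of the upper unit at C3=C4 with loss of ethylene, and mild hydrolysis of the enol ether gives the ketone without touching C2.

Step 13
Reactants: 17 (2R)-5,7-bis(benzyloxy)-2-[4-(benzyloxy)phenyl]chroman-3-one
Product: 18 (2R,3R)-5,7-bis(benzyloxy)-2-[4-(benzyloxy)phenyl]chroman-3-ol (5,7,4'-tri-O-benzyl-(−)-epiafzelechin)
Conditions: LiBH(s-Bu)3 (L-selectride), LiBr, THF, −78 °C; then H2O
Reagents that add atoms: none
Why: Substrate-controlled ketone reduction with hydride delivered anti to the C2 aryl group, which should give the 2,3-cis alcohol (3R).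

Step 14
Reactants: 18 5,7,4'-tri-O-benzyl-(−)-epiafzelechin
Product: 19 4β-(2-ethoxyethoxy)-5,7,4'-tri-O-benzyl-(−)-epiafzelechin (2,3-cis, 3,4-trans; free 3-OH)
Conditions: DDQ (2 equiv), 2-ethoxyethanol (5 equiv), CH2Cl2, rt
Reagents that add atoms: 2-ethoxyethanol, CCOCCO
Why: Benzylic oxidation, in which DDQ abstracts hydride from C4 (activated by the two ring A oxygens) and the alcohol traps the cation anti to the C3 hydroxyl; this C4 center is ionized again in step 15.

Step 15
Reactants: 19 4β-(2-ethoxyethoxy)-5,7,4'-tri-O-benzyl-(−)-epiafzelechin; 11 5,7,3',4'-tetra-O-benzyl-(−)-epicatechin (4 equiv)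
Product: 20 hepta-O-benzyl ether of epiafzelechin-(4β→8)-epicatechin (all seven phenols benzylated, both 3-OH free)
Conditions: TMSOTf (cat.), CH2Cl2, −78 °C; aq. NaHCO3
Reagents that add atoms: none
Why: Lewis-acid-promoted Friedel–Crafts-type interflavan coupling, in which the C4 cation is attacked by C8 of ring A of 11 (less hindered than C6, which lies between two benzyloxy groups) anti to the C3 hydroxyl, so C3 sets the new C4 center as 3,4-trans (4β, 4R); excess 11 suppresses chain growth.

Step 16
Reactants: 20 hepta-O-benzyl ether of epiafzelechin-(4β→8)-epicatechin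
Product: 21 (−)-epiafzelechin-(4β→8)-(−)-epicatechin
Conditions: H2 (1 atm), Pd(OH)2/C, THF/MeOH/H2O, rt
Reagents that add atoms: none
Why: Hydrogenolysis of the seven benzyl ethers under neutral conditions should leave the chroman C2–O bonds and the interflavan bond intact and creates no stereocenter.

Compound list
1 | 2,4,6-trihydroxybenzaldehyde | O=Cc1c(O)cc(O)cc1O | starting material
2 | 2,4-bis(benzyloxy)-6-hydroxybenzaldehyde | O=Cc1c(O)cc(OCc2ccccc2)cc1OCc1ccccc1 | intermediate
3 | 3,5-bis(benzyloxy)-2-vinylphenol | C=Cc1c(O)cc(OCc2ccccc2)cc1OCc1ccccc1 | intermediate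
4 | methyl 2-(3,4-dihydroxyphenyl)acetate | COC(=O)Cc1ccc(O)c(O)c1 | starting material
5 | methyl 2-[3,4-bis(benzyloxy)phenyl]acetate | COC(=O)Cc1ccc(OCc2ccccc2)c(OCc2ccccc2)c1 | intermediate
6 | methyl 2-[3,4-bis(benzyloxy)phenyl]-2-diazoacetate | COC(=O)C(=[N+]=[N-])c1ccc(OCc2ccccc2)c(OCc2ccccc2)c1 | intermediate
7 | methyl (2R)-2-[3,5-bis(benzyloxy)-2-vinylphenoxy]-2-[3,4-bis(benzyloxy)phenyl]acetate | C=Cc1c(OCc2ccccc2)cc(OCc2ccccc2)cc1O[C@H](c1ccc(OCc2ccccc2)c(OCc2ccccc2)c1)C(=O)OC | intermediate
8 | 1,5-bis(benzyloxy)-3-{[(1R)-1-[3,4-bis(benzyloxy)phenyl]-2-methoxyprop-2-en-1-yl]oxy}-2-vinylbenzene | C=Cc1c(OCc2ccccc2)cc(OCc2ccccc2)cc1O[C@H](c1ccc(OCc2ccccc2)c(OCc2ccccc2)c1)C(=C)OC | intermediate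
9 | (2R)-5,7-bis(benzyloxy)-2-[3,4-bis(benzyloxy)phenyl]-3-methoxy-2H-chromene (not isolated) | COC1=Cc2c(OCc3ccccc3)cc(OCc3ccccc3)cc2O[C@@H]1c1ccc(OCc2ccccc2)c(OCc2ccccc2)c1 | intermediate
10 | (2R)-5,7-bis(benzyloxy)-2-[3,4-bis(benzyloxy)phenyl]chroman-3-one | O=C1Cc2c(OCc3ccccc3)cc(OCc3ccccc3)cc2O[C@@H]1c1ccc(OCc2ccccc2)c(OCc2ccccc2)c1 | intermediate
11 | (2R,3R)-5,7-bis(benzyloxy)-2-[3,4-bis(benzyloxy)phenyl]chroman-3-ol (tetra-O-benzyl-(−)-epicatechin) | O[C@@H]1Cc2c(OCc3ccccc3)cc(OCc3ccccc3)cc2O[C@@H]1c1ccc(OCc2ccccc2)c(OCc2ccccc2)c1 | intermediate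
12 | methyl 2-[4-(benzyloxy)phenyl]acetate | COC(=O)Cc1ccc(OCc2ccccc2)cc1 | starting material
13 | methyl 2-[4-(benzyloxy)phenyl]-2-diazoacetate | COC(=O)C(=[N+]=[N-])c1ccc(OCc2ccccc2)cc1 | intermediate
14 | methyl (2R)-2-[3,5-bis(benzyloxy)-2-vinylphenoxy]-2-[4-(benzyloxy)phenyl]acetate | C=Cc1c(OCc2ccccc2)cc(OCc2ccccc2)cc1O[C@H](c1ccc(OCc2ccccc2)cc1)C(=O)OC | intermediate
15 | 1,5-bis(benzyloxy)-3-{[(1R)-1-[4-(benzyloxy)phenyl]-2-methoxyprop-2-en-1-yl]oxy}-2-vinylbenzene | C=Cc1c(OCc2ccccc2)cc(OCc2ccccc2)cc1O[C@H](c1ccc(OCc2ccccc2)cc1)C(=C)OC | intermediate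
16 | (2R)-5,7-bis(benzyloxy)-2-[4-(benzyloxy)phenyl]-3-methoxy-2H-chromene (not isolated) | COC1=Cc2c(OCc3ccccc3)cc(OCc3ccccc3)cc2O[C@@H]1c1ccc(OCc2ccccc2)cc1 | intermediate
17 | (2R)-5,7-bis(benzyloxy)-2-[4-(benzyloxy)phenyl]chroman-3-one | O=C1Cc2c(OCc3ccccc3)cc(OCc3ccccc3)cc2O[C@@H]1c1ccc(OCc2ccccc2)cc1 | intermediate
18 | (2R,3R)-5,7-bis(benzyloxy)-2-[4-(benzyloxy)phenyl]chroman-3-ol (tri-O-benzyl-(−)-epiafzelechin) | O[C@@H]1Cc2c(OCc3ccccc3)cc(OCc3ccccc3)cc2O[C@@H]1c1ccc(OCc2ccccc2)cc1 | intermediate
19 | 4β-(2-ethoxyethoxy)-5,7,4'-tri-O-benzyl-(−)-epiafzelechin (2,3-cis, 3,4-trans) | c1ccccc1COc1ccc([C@H]2Oc3cc(OCc4ccccc4)cc(OCc4ccccc4)c3[C@H](OCCOCC)[C@H]2O)cc1 | intermediate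
20 | hepta-O-benzyl ether of epiafzelechin-(4β→8)-epicatechin | c1ccccc1COc1ccc([C@H]2Oc3cc(OCc4ccccc4)cc(OCc4ccccc4)c3[C@H](c3c(OCc4ccccc4)cc(OCc4ccccc4)c4c3O[C@H](c3ccc(OCc5ccccc5)c(OCc5ccccc5)c3)[C@H](O)C4)[C@H]2O)cc1 | intermediate
21 | (−)-epiafzelechin-(4β→8)-(−)-epicatechin | Oc1ccc([C@H]2Oc3cc(O)cc(O)c3[C@H](c3c(O)cc(O)c4c3O[C@H](c3ccc(O)c(O)c3)[C@H](O)C4)[C@H]2O)cc1 | target

Total step count: 16.
Longest linear sequence: 9 steps (steps 1, 2, 10, 11, 12, 13, 14, 15, 16).

Steps most likely to fail

1. Step 7 (step 12 is the same chemistry in the other series). Three processes threaten it: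
- the ruthenium carbene may rest as a chelate with the ortho-benzyloxy oxygen of the 2,6-dioxygenated styrene and fail to turn over on the hindered enol ether;
- ruthenium hydride may move the double bond to C2=C3 and erase C2;
- the ketone may enolize toward C2 during hydrolysis.

Fallback: setting out from ester 7, a titanium-alkylidene olefinic-ester cyclization (TiCl4, Zn, PbCl2 cat., TMEDA, CH3CHBr2, THF, 65 °C). The titanium ethylidene first exchanges with the vinyl group, and the resulting titanium benzylidene then olefinates the ester carbonyl within the molecule. This carbonyl–olefin closure forms the same C3=C4 bond and should give enol ether 9 without ruthenium and without a separate methylenation. Buffered hydrolysis (oxalic acid, THF/H2O, 0 °C) returns to the route at ketone 10. No compound outside the numbered list arises (entry F0).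

2. Step 5 (step 10 is the same chemistry). The carbene may be transferred to the electron-rich styrene (cyclopropanation) instead of the O–H bond, the cationic palladium may start oligomerization of the vinylphenol, or the ortho-substituted phenol may erode the facial control of the proton shift.

Fallback: setting out from diazo ester 6, oxidation with dimethyldioxirane (acetone, 0 °C) should give methyl 2-[3,4-bis(benzyloxy)phenyl]-2-oxoacetate F1. Asymmetric transfer hydrogenation (RuCl(p-cymene)[(R,R)-TsDPEN], HCO2H/Et3N, rt) should reduce it to methyl (2S)-2-[3,4-bis(benzyloxy)phenyl]-2-hydroxyacetate F2, with the catalyst antipode chosen by the usual aryl-directed model. Mitsunobu etherification of F2 with phenol 3 (PPh3, DIAD, THF, 0 °C) inverts the carbinol center and returns to the route at ester 7.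

3. Step 2. The electron-rich 2-vinylphenol may dimerize or polymerize through its quinone methide tautomer during isolation or storage.

Fallback: the free vinylphenol is never made. Setting out from salicylaldehyde 2, Mitsunobu etherification (PPh3, DIAD, THF, 0 °C) with the mandelate F2 of the preceding fallback should give, with inversion, methyl (2R)-2-[3,5-bis(benzyloxy)-2-formylphenoxy]-2-[3,4-bis(benzyloxy)phenyl]acetate F3. Excess Cp2TiMe2 (toluene/THF, 65 °C) then methylenates the aldehyde and the ester in one operation and returns to the route at diene 8.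

Further compounds
F0 | step 7 | none | none
F1 | step 5 | methyl 2-[3,4-bis(benzyloxy)phenyl]-2-oxoacetate | COC(=O)C(=O)c1ccc(OCc2ccccc2)c(OCc2ccccc2)c1
F2 | step 5 | methyl (2S)-2-[3,4-bis(benzyloxy)phenyl]-2-hydroxyacetate | O[C@@H](c1ccc(OCc2ccccc2)c(OCc2ccccc2)c1)C(=O)OC
F3 | step 2 | methyl (2R)-2-[3,5-bis(benzyloxy)-2-formylphenoxy]-2-[3,4-bis(benzyloxy)phenyl]acetate | O=Cc1c(OCc2ccccc2)cc(OCc2ccccc2)cc1O[C@H](c1ccc(OCc2ccccc2)c(OCc2ccccc2)c1)C(=O)OC
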